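**Retrosynthetic overview**
- The target, (13S,14R)-13-hydroxy-ent-labd-7-ene-14,15-diyl diacetate, is cut at the acetates and at C14–O/C15–O: triol from the Sharpless epoxide of (13E)-ent-labda-7,13-dien-15-ol by Payne rearrangement and hydroxide opening.
- C12–C16 are added to C11 of ent-drimenol by propargylation, then zirconium-catalysed methylalumination and formaldehyde trapping.
- The strategy rests on ring B: its bonds C5–C10 and C8–C9 stand 1,4 to each other and C10 is the quaternary carbon shared with ring A. One intramolecular [4+2] of a C9=C10 enimide onto a C5=C6–C7=C8 silyloxydiene, joined through C1–C4, therefore forms rings A and B together (step 9).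
- The adduct keeps its enol ether at C6=C7, so the Δ7 alkene is reached by hydrolysis to the C7 ketone, re-enolisation toward C8 as the enol triflate, and reduction.
- The trienimide comes from 2,2-dimethylpent-4-enal: B-alkyl Suzuki coupling with the E enol triflate of methyl acetoacetate (fixes the E C9=C10 geometry), Horner–Wadsworth–Emmons olefination (C5=C6), silylation.

Key step: step 9

Remark: labdane numbering is used for every compound (C11 on C9, C17 = methyl on C8, C18/C19 on C4, C20 = methyl on C10); α is the face of C20, β the face of H5 and H9.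
Remark (assumption): the sense of induction in step 9 is assigned from the square-planar chelate model of copper bis(oxazoline) enimide cycloadditions, which calls for the (S,S)-ligand; the assignment of step 18 rests on the usual tartrate rule for E 3-methyl-2-alken-1-ols.

**Step 1**
Reactants: 1 2,2-dimethylpent-4-enal
Product: 2 2-(2-methylpent-4-en-2-yl)-1,3-dioxolane
Conditions: HOCH2CH2OH, p-TsOH (cat.), benzene, reflux, Dean–Stark
Reagents that add atoms: ethylene glycol, OCCO
Why: Acid-catalysed acetalisation with azeotropic removal of water masks the non-enolisable aldehyde so that the terminal alkene can be hydroborated in step 3.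

**Step 2**
Reactants: 3 methyl acetoacetate
Product: 4 methyl (2E)-3-{[(trifluoromethyl)sulfonyl]oxy}but-2-enoate
Conditions: Tf2O, aq. Me4NOH, hexanes, 5 °C
Reagents that add atoms: trifluoromethanesulfonic anhydride, O=S(=O)(OS(=O)(=O)C(F)(F)F)C(F)(F)F
Why: O-Triflation of the β-keto ester enolate, in which the non-chelating tetramethylammonium counter-ion should favour the extended enolate and hence the E enol triflate (triflate trans to the ester).

**Step 3**
Reactants: 2 2-(2-methylpent-4-en-2-yl)-1,3-dioxolane; 4 methyl (2E)-3-{[(trifluoromethyl)sulfonyl]oxy}but-2-enoate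
Product: 6 methyl (2E)-7-(1,3-dioxolan-2-yl)-3,7-dimethyloct-2-enoate, via B-alkyl-9-borabicyclononane 5 (not isolated)
Conditions: 9-BBN-H, THF, 0 °C → rt; then 4, PdCl2(dppf) (5 mol%), AsPh3, Cs2CO3, DMF/H2O, rt
Reagents that add atoms: none
Why: Anti-Markovnikov hydroboration of the terminal alkene followed by B-alkyl Suzuki–Miyaura coupling, which goes with retention at the sp2 carbon and so fixes the E geometry of the future C9=C10 dienophile (C11 cis to C20).

**Step 4**
Reactants: 6 methyl (2E)-7-(1,3-dioxolan-2-yl)-3,7-dimethyloct-2-enoate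
Product: 7 (2E)-7-(1,3-dioxolan-2-yl)-3,7-dimethyloct-2-enoic acid
Conditions: LiOH, THF/MeOH/H2O, 45 °C; then 1 M HCl to pH 4, 0 °C
Reagents that add atoms: lithium hydroxide, [Li+].[OH-]
Why: Ester saponification, in which the dioxolane is stable to base and should survive the brief cold acidification.

**Step 5**
Reactants: 7 (2E)-7-(1,3-dioxolan-2-yl)-3,7-dimethyloct-2-enoic acid; 8 oxazolidin-2-one
Product: 10 3-[(2E)-7-(1,3-dioxolan-2-yl)-3,7-dimethyloct-2-enoyl]oxazolidin-2-one, via mixed pivalic anhydride 9 (not isolated)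
Conditions: t-BuCOCl, Et3N, THF, −20 °C; then 8, LiCl, −20 °C → rt
Reagents that add atoms: none
Why: N-Acylation of the oxazolidinone through the mixed pivalic anhydride, whose hindered pivaloyl carbonyl directs attack to the enoyl carbonyl, under amine/LiCl conditions mild enough not to deconjugate the E enoate.

**Step 6**
Reactants: 10 3-[(2E)-7-(1,3-dioxolan-2-yl)-3,7-dimethyloct-2-enoyl]oxazolidin-2-one
Product: 11 3-[(2E)-3,7,7-trimethyl-8-oxooct-2-enoyl]oxazolidin-2-one
Conditions: 1 M HCl, THF, 40 °C
Reagents that add atoms: water, O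
Why: Acid hydrolysis of the acetal frees the neopentyl aldehyde, while the enimide is inert to dilute aqueous acid.

**Step 7**
Reactants: 11 3-[(2E)-3,7,7-trimethyl-8-oxooct-2-enoyl]oxazolidin-2-one; 12 dimethyl (2-oxobutyl)phosphonate
Product: 13 3-[(2E,8E)-3,7,7-trimethyl-10-oxododeca-2,8-dienoyl]oxazolidin-2-one
Conditions: LiCl, i-Pr2NEt, MeCN, rt
Reagents that add atoms: none
Why: Horner–Wadsworth–Emmons olefination of the non-enolisable aldehyde with the lithium-chelated ketophosphonate anion should give the E enone (C5=C6), and the mild amine base leaves the imide alone.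

**Step 8**
Reactants: 13 3-[(2E,8E)-3,7,7-trimethyl-10-oxododeca-2,8-dienoyl]oxazolidin-2-one
Product: 14 3-[(2E,8E,10Z)-10-(tert-butyldimethylsilyloxy)-3,7,7-trimethyldodeca-2,8,10-trienoyl]oxazolidin-2-one
Conditions: TBSOTf, Et3N, CH2Cl2, −78 → 0 °C
Reagents that add atoms: tert-butyldimethylsilyl trifluoromethanesulfonate, CC(C)(C)[Si](C)(C)OS(=O)(=O)C(F)(F)F
Why: Soft enolisation and O-silylation of the ethyl ketone, which can enolise only toward C8 because quaternary C4 leaves no γ-hydrogen, should give the Z silyl enol ether (methyl on the outside of the diene).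

**Step 9**
Reactants: 14 3-[(2E,8E,10Z)-10-(tert-butyldimethylsilyloxy)-3,7,7-trimethyldodeca-2,8,10-trienoyl]oxazolidin-2-one
Product: 15 3-{[(1R,2S,4aR,8aR)-3-(tert-butyldimethylsilyloxy)-2,5,5,8a-tetramethyl-1,2,4a,5,6,7,8,8a-octahydronaphthalen-1-yl]carbonyl}oxazolidin-2-one
Conditions: [Cu((S,S)-t-Bu-box)](SbF6)2 (10 mol%, divalent copper; from CuCl2, 2,2'-(propane-2,2-diyl)bis[(4S)-4-tert-butyl-4,5-dihydrooxazole] and AgSbF6), 4 Å MS, CH2Cl2 (0.01 M), rt
Reagents that add atoms: none
Why: Proposed new method: chelation of both imide carbonyls to the square-planar divalent copper centre activates the s-cis enimide, and the tethered 2-silyloxydiene should add in a concerted but asynchronous [4+2] in which the bond from C5 to the β-carbon C10 runs ahead of the C8–C9 bond; the closest known reaction is the copper bis(oxazoline)-catalysed type 1 intramolecular Diels–Alder reaction of 2,8,10-trienoyl oxazolidinones with a β-monosubstituted dienophile, extended here to a β,β-disubstituted one that creates quaternary C10. Ring B closes as the six-membered ring of the cycloaddition (bonds C5–C10 and C8–C9), and ring A closes in the same event as the six-membered ring annulated through the C1–C3 tether when C5–C10 forms. The tert-butyl group of the (S,S)-ligand should shield the Si face of C9, so that the diene adds to the Re face and fixes C9 and, through the E geometry of the dienophile (C11 cis to C20), C10; C5 follows from the carbonyl-endo, tether-exo transition state, which gives the trans ring fusion, and C8 from the Z geometry of the enol ether (its configuration is erased in step 11). The step needs face and endo selectivity, secured by the rigid chelate and by the gem-dimethyl group at C4, whose Thorpe–Ingold effect favours the folded reactive conformer. Since the nucleophilic enol ether carbon C8 has to bond to the α-carbon C9, a stepwise Mukaiyama–Michael route cannot reach the adduct and only costs material through intermolecular addition, which high dilution and molecular sieves should suppress.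

**Step 10**
Reactants: 15 3-{[(1R,2S,4aR,8aR)-3-(tert-butyldimethylsilyloxy)-2,5,5,8a-tetramethyl-1,2,4a,5,6,7,8,8a-octahydronaphthalen-1-yl]carbonyl}oxazolidin-2-one
Product: 16 3-(7-oxo-ent-driman-11-oyl)oxazolidin-2-one, 8β-methyl (equatorial) epimer
Conditions: 1 M HCl, THF, rt
Reagents that add atoms: none
Why: Protodesilylation of the silyl enol ether (protonation at C6) unmasks the C7 ketone, and acid-catalysed enolisation toward C8 should let the methyl group settle equatorial; either C8 epimer serves step 11.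

**Step 11**
Reactants: 16 3-(7-oxo-ent-driman-11-oyl)oxazolidin-2-one
Product: 17 3-[7-(trifluoromethylsulfonyloxy)-ent-drim-7-en-11-oyl]oxazolidin-2-one
Conditions: Tf2O, 2,6-di-tert-butyl-4-methylpyridine, CH2Cl2, 0 °C → rt
Reagents that add atoms: trifluoromethanesulfonic anhydride, O=S(=O)(OS(=O)(=O)C(F)(F)F)C(F)(F)F
Why: Enol triflate formation under non-basic conditions (O-triflation, then loss of a proton to the hindered pyridine) should favour the more substituted C7=C8 triflate, as known for 2-alkylcyclohexanones, and spares the C9–H next to the imide.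

**Step 12**
Reactants: 17 3-[7-(trifluoromethylsulfonyloxy)-ent-drim-7-en-11-oyl]oxazolidin-2-one
Product: 18 11-hydroxy-ent-drim-7-en-7-yl trifluoromethanesulfonate
Conditions: LiBH4, H2O (1 equiv), Et2O, 0 °C
Reagents that add atoms: none
Why: Hydride reduction of the exocyclic imide carbonyl releases the primary C11 alcohol and the oxazolidinone, while the enol triflate and C9 are untouched by this weakly basic hydride.

**Step 13**
Reactants: 18 11-hydroxy-ent-drim-7-en-7-yl trifluoromethanesulfonate
Product: 19 ent-drimenol, [(1R,4aR,8aR)-2,5,5,8a-tetramethyl-1,4,4a,5,6,7,8,8a-octahydronaphthalen-1-yl]methanol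
Conditions: Pd(OAc)2 (5 mol%), PPh3, n-Bu3N, HCO2H, DMF, 60 °C
Reagents that add atoms: none
Why: Palladium-catalysed formate hydrogenolysis of the enol triflate (oxidative addition, formate exchange, decarboxylation, reductive elimination) replaces OTf by H without moving the double bond, giving the Δ7 alkene.

**Step 14**
Reactants: 19 ent-drimenol
Product: 20 11-iodo-ent-drim-7-ene
Conditions: PPh3, I2, imidazole, toluene, rt → 60 °C
Reagents that add atoms: iodine, [I][I]
Why: Appel-type iodination, in which iodide displaces the alkoxyphosphonium group by SN2 at the primary C11, which is not a stereocentre.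

**Step 15**
Reactants: 20 11-iodo-ent-drim-7-ene; 21 1-(trimethylsilyl)propyne
Product: 23 14-(trimethylsilyl)-15,16-dinor-ent-labd-7-en-13-yne, via 3-lithio-1-(trimethylsilyl)propyne 22 (not isolated)
Conditions: 21, n-BuLi, THF, −78 → −20 °C; then 20, DMPU, −78 °C → rt
Reagents that add atoms: none
Why: SN2 alkylation of the primary iodide by lithiated 1-(trimethylsilyl)propyne, whose silyl group steers the ambident anion to its propargylic carbon, adds C12–C14.

**Step 16**
Reactants: 23 14-(trimethylsilyl)-15,16-dinor-ent-labd-7-en-13-yne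
Product: 24 15,16-dinor-ent-labd-7-en-13-yne
Conditions: K2CO3, MeOH/THF, rt
Reagents that add atoms: none
Why: Base-catalysed methanolysis of the C(sp)–Si bond gives the terminal alkyne.

**Step 17**
Reactants: 24 15,16-dinor-ent-labd-7-en-13-yne
Product: 27 (13E)-ent-labda-7,13-dien-15-ol, via alkenyldimethylalane 25 (not isolated), via lithium alkenylaluminate 26 (not isolated)
Conditions: Me3Al, Cp2ZrCl2 (0.25 equiv), CH2Cl2, rt; volatiles removed; n-BuLi, THF, −78 °C; (CH2O)n, → rt
Reagents that add atoms: trimethylaluminium, C[Al](C)C; paraformaldehyde (as formaldehyde), C=O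
Why: Zirconium-catalysed syn carboalumination (Negishi carboalumination) puts the methyl group on C13 and aluminium on C14, and the derived aluminate adds to formaldehyde with retention, so the 13E allylic alcohol results; the trisubstituted ring alkene does not react.

**Step 18**
Reactants: 27 (13E)-ent-labda-7,13-dien-15-ol
Product: 28 (13S,14S)-13,14-epoxy-ent-labd-7-en-15-ol
Conditions: Ti(OiPr)4 (10 mol%), L-(+)-diisopropyl tartrate (12 mol%), t-BuOOH, 4 Å MS, CH2Cl2, −20 °C
Reagents that add atoms: tert-butyl hydroperoxide, CC(C)(C)OO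
Why: Sharpless asymmetric epoxidation acts only on the allylic alcohol, not on the Δ7 alkene, and with the L-(+)-tartrate an E 3-methyl-2-alken-1-ol of the geraniol type should be epoxidised on the face that gives the (13S,14S)-epoxide under reagent control.

**Step 19**
Reactants: 28 (13S,14S)-13,14-epoxy-ent-labd-7-en-15-ol
Product: 30 (13S,14R)-ent-labd-7-ene-13,14,15-triol, via 14,15-epoxy-13-ol 29 (not isolated)
Conditions: 0.5 M NaOH, t-BuOH/H2O, 75 °C
Reagents that add atoms: water, O
Why: Payne rearrangement (the C15 alkoxide opens the epoxide at C14 with inversion, giving 14R, while the epoxide oxygen stays on C13 as the 13S tertiary alcohol) followed by hydroxide opening of the terminal epoxide at C15; direct hydroxide attack at C14 would give the same triol, and the basic medium spares the Δ7 alkene.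

**Step 20**
Reactants: 30 (13S,14R)-ent-labd-7-ene-13,14,15-triol
Product: 31 (13S,14R)-13-hydroxy-ent-labd-7-ene-14,15-diyl diacetate
Conditions: Ac2O, pyridine, rt
Reagents that add atoms: acetic anhydride, CC(=O)OC(C)=O
Why: Acetylation of the primary and secondary hydroxyl groups, the tertiary 13-OH being too hindered to be acylated under these conditions.

**Compound list**
1 | 2,2-dimethylpent-4-enal | C=CCC(C)(C)C=O | starting material
2 | 2-(2-methylpent-4-en-2-yl)-1,3-dioxolane | C=CCC(C)(C)C1OCCO1 | intermediate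
3 | methyl acetoacetate | CC(=O)CC(=O)OC | starting material
4 | methyl (2E)-3-{[(trifluoromethyl)sulfonyl]oxy}but-2-enoate | COC(=O)/C=C(\C)OS(=O)(=O)C(F)(F)F | intermediate
5 | 9-[4-(1,3-dioxolan-2-yl)-4-methylpentyl]-9-borabicyclo[3.3.1]nonane | CC(C)(CCCB1C2CCCC1CCC2)C1OCCO1 | intermediate (not isolated)
6 | methyl (2E)-7-(1,3-dioxolan-2-yl)-3,7-dimethyloct-2-enoate | COC(=O)/C=C(\C)CCCC(C)(C)C1OCCO1 | intermediate
7 | (2E)-7-(1,3-dioxolan-2-yl)-3,7-dimethyloct-2-enoic acid | OC(=O)/C=C(\C)CCCC(C)(C)C1OCCO1 | intermediate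
8 | oxazolidin-2-one | O=C1NCCO1 | starting material
9 | (2E)-7-(1,3-dioxolan-2-yl)-3,7-dimethyloct-2-enoic pivalic anhydride | CC(C)(C)C(=O)OC(=O)/C=C(\C)CCCC(C)(C)C1OCCO1 | intermediate (not isolated)
10 | 3-[(2E)-7-(1,3-dioxolan-2-yl)-3,7-dimethyloct-2-enoyl]oxazolidin-2-one | O=C1OCCN1C(=O)/C=C(\C)CCCC(C)(C)C2OCCO2 | intermediate
11 | 3-[(2E)-3,7,7-trimethyl-8-oxooct-2-enoyl]oxazolidin-2-one | O=C1OCCN1C(=O)/C=C(\C)CCCC(C)(C)C=O | intermediate
12 | dimethyl (2-oxobutyl)phosphonate | CCC(=O)CP(=O)(OC)OC | starting material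
13 | 3-[(2E,8E)-3,7,7-trimethyl-10-oxododeca-2,8-dienoyl]oxazolidin-2-one | O=C1OCCN1C(=O)/C=C(\C)CCCC(C)(C)/C=C/C(=O)CC | intermediate
14 | 3-[(2E,8E,10Z)-10-(tert-butyldimethylsilyloxy)-3,7,7-trimethyldodeca-2,8,10-trienoyl]oxazolidin-2-one | O=C1OCCN1C(=O)/C=C(\C)CCCC(C)(C)/C=C/C(O[Si](C)(C)C(C)(C)C)=C/C | intermediate
15 | 3-{[(1R,2S,4aR,8aR)-3-(tert-butyldimethylsilyloxy)-2,5,5,8a-tetramethyl-1,2,4a,5,6,7,8,8a-octahydronaphthalen-1-yl]carbonyl}oxazolidin-2-one (trans-fused; 5β-H, 8α-CH3, 9β-H, 10α-CH3; C6=C7 silyl enol ether) | O=C1OCCN1C(=O)[C@@H]2[C@H](C)C(O[Si](C)(C)C(C)(C)C)=C[C@@H]3C(C)(C)CCC[C@@]23C | intermediate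
16 | 3-(7-oxo-ent-driman-11-oyl)oxazolidin-2-one (5β-H, 8β-CH3, 9β-H, 10α-CH3) | O=C1OCCN1C(=O)[C@@H]2[C@@H](C)C(=O)C[C@@H]3C(C)(C)CCC[C@@]23C | intermediate
17 | 3-[7-(trifluoromethylsulfonyloxy)-ent-drim-7-en-11-oyl]oxazolidin-2-one | O=C1OCCN1C(=O)[C@@H]2C(C)=C(OS(=O)(=O)C(F)(F)F)C[C@@H]3C(C)(C)CCC[C@@]23C | intermediate
18 | 11-hydroxy-ent-drim-7-en-7-yl trifluoromethanesulfonate | OC[C@@H]1C(C)=C(OS(=O)(=O)C(F)(F)F)C[C@@H]2C(C)(C)CCC[C@@]12C | intermediate
19 | ent-drimenol, [(1R,4aR,8aR)-2,5,5,8a-tetramethyl-1,4,4a,5,6,7,8,8a-octahydronaphthalen-1-yl]methanol | OC[C@@H]1C(C)=CC[C@@H]2C(C)(C)CCC[C@@]12C | intermediate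
20 | 11-iodo-ent-drim-7-ene | IC[C@@H]1C(C)=CC[C@@H]2C(C)(C)CCC[C@@]12C | intermediate
21 | 1-(trimethylsilyl)propyne | CC#C[Si](C)(C)C | starting material
22 | 3-lithio-1-(trimethylsilyl)propyne | [Li]CC#C[Si](C)(C)C | intermediate (not isolated)
23 | 14-(trimethylsilyl)-15,16-dinor-ent-labd-7-en-13-yne | C[Si](C)(C)C#CCC[C@@H]1C(C)=CC[C@@H]2C(C)(C)CCC[C@@]12C | intermediate
24 | 15,16-dinor-ent-labd-7-en-13-yne | C#CCC[C@@H]1C(C)=CC[C@@H]2C(C)(C)CCC[C@@]12C | intermediate
25 | (13E)-14-(dimethylalumanyl)-15-nor-ent-labda-7,13-diene | C[Al](C)/C=C(\C)CC[C@@H]1C(C)=CC[C@@H]2C(C)(C)CCC[C@@]12C | intermediate (not isolated)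
26 | lithium butyl(dimethyl)[(13E)-15-nor-ent-labda-7,13-dien-14-yl]aluminate | [Li+].CCCC[Al-](C)(C)/C=C(\C)CC[C@@H]1C(C)=CC[C@@H]2C(C)(C)CCC[C@@]12C | intermediate (not isolated)
27 | (13E)-ent-labda-7,13-dien-15-ol | OC/C=C(\C)CC[C@@H]1C(C)=CC[C@@H]2C(C)(C)CCC[C@@]12C | intermediate
28 | (13S,14S)-13,14-epoxy-ent-labd-7-en-15-ol | OC[C@@H]1O[C@@]1(C)CC[C@@H]2C(C)=CC[C@@H]3C(C)(C)CCC[C@@]23C | intermediate
29 | (13S,14R)-14,15-epoxy-ent-labd-7-en-13-ol | C1O[C@H]1[C@@](C)(O)CC[C@@H]2C(C)=CC[C@@H]3C(C)(C)CCC[C@@]23C | intermediate (not isolated)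
30 | (13S,14R)-ent-labd-7-ene-13,14,15-triol | OC[C@@H](O)[C@@](C)(O)CC[C@@H]1C(C)=CC[C@@H]2C(C)(C)CCC[C@@]12C | intermediate
31 | (13S,14R)-13-hydroxy-ent-labd-7-ene-14,15-diyl diacetate, (5R,9R,10R) | CC(=O)OC[C@@H](OC(C)=O)[C@@](C)(O)CC[C@@H]1C(C)=CC[C@@H]2C(C)(C)CCC[C@@]12C | target

**Step count**
Total: 20 steps. Longest linear sequence: 19 steps (steps 1 and 3–20; step 2 makes the coupling partner 4).

**Steps most likely to fail**

1. Step 9 (proposed new method). The β,β-disubstituted enimide may be too weakly activated or too hindered for the chelated catalyst; desilylation of the dienol ether, intermolecular Michael addition or an unselective background cycloaddition could then take over, and face selectivity would be lost. Fallback by known chemistry, from 14: an uncatalysed thermal intramolecular Diels–Alder reaction (toluene, 170 °C, sealed tube, BHT, a little N,O-bis(trimethylsilyl)acetamide as acid scavenger) should give the trans-fused endo adduct as the racemate of 15, F1, after removal of cis-fused isomers by chromatography. Preparative chromatography on a chiral stationary phase (cellulose tris(3,5-dimethylphenylcarbamate), hexane/i-PrOH) then gives 15, where the route is rejoined.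

2. Step 11. Loss of regiocontrol in the enolisation: deprotonation of the O-triflyl oxocarbenium ion toward C6 instead of C8 would lead on to the Δ6 alkene. Fallback from 16: Li(s-Bu)3BH in THF at −78 °C should reduce the ketone from the equatorial side to the axial alcohol, 3-(7β-hydroxy-ent-driman-11-oyl)oxazolidin-2-one F2. Anti elimination with Martin sulfurane, Ph2S[OC(CF3)2Ph]2, in CH2Cl2 should then remove the axial 8α-H in preference and give 3-(ent-drim-7-en-11-oyl)oxazolidin-2-one F3. LiBH4 reduction as in step 12 gives 19.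

3. Step 15. Slow substitution at the β-branched, neopentyl-like C11 with competing E2 elimination toward the exocyclic C9=C11 alkene. Fallback from 19, with C11 as an electrophilic carbonyl instead: Dess–Martin periodinane/NaHCO3 gives ent-drim-7-en-11-al F4. Wittig olefination with Ph3P=CHCO2Me (toluene, 80 °C, no added base) gives methyl (11E)-14,15,16-trinor-ent-labda-7,11-dien-13-oate F5. Mg in MeOH reduces the conjugated double bond to methyl 14,15,16-trinor-ent-labd-7-en-13-oate F6. (i-Bu)2AlH at −78 °C gives 14,15,16-trinor-ent-labd-7-en-13-al F7. Ohira–Bestmann homologation (dimethyl (1-diazo-2-oxopropyl)phosphonate, K2CO3, MeOH) then gives 24.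

**Further compounds**
F1 | step 9 | racemate of 15 (both enantiomers, relative configuration as in 15) | O=C1OCCN1C(=O)[C@@H]2[C@H](C)C(O[Si](C)(C)C(C)(C)C)=C[C@@H]3C(C)(C)CCC[C@@]23C.O=C1OCCN1C(=O)[C@H]2[C@@H](C)C(O[Si](C)(C)C(C)(C)C)=C[C@H]3C(C)(C)CCC[C@]23C
F2 | step 11 | 3-(7β-hydroxy-ent-driman-11-oyl)oxazolidin-2-one (axial 7-OH, 8β-CH3) | O=C1OCCN1C(=O)[C@@H]2[C@@H](C)[C@@H](O)C[C@@H]3C(C)(C)CCC[C@@]23C
F3 | step 11 | 3-(ent-drim-7-en-11-oyl)oxazolidin-2-one | O=C1OCCN1C(=O)[C@@H]2C(C)=CC[C@@H]3C(C)(C)CCC[C@@]23C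
F4 | step 15 | ent-drim-7-en-11-al | O=C[C@@H]1C(C)=CC[C@@H]2C(C)(C)CCC[C@@]12C
F5 | step 15 | methyl (11E)-14,15,16-trinor-ent-labda-7,11-dien-13-oate | COC(=O)/C=C/[C@@H]1C(C)=CC[C@@H]2C(C)(C)CCC[C@@]12C
F6 | step 15 | methyl 14,15,16-trinor-ent-labd-7-en-13-oate | COC(=O)CC[C@@H]1C(C)=CC[C@@H]2C(C)(C)CCC[C@@]12C
F7 | step 15 | 14,15,16-trinor-ent-labd-7-en-13-al | O=CCC[C@@H]1C(C)=CC[C@@H]2C(C)(C)CCC[C@@]12C
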